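**Retrosynthetic overview**
1. Target ⇐ late monoepoxidation of the cis-5,6-disubstituted cyclohexa-1,3-diene ketone, on the face opposite the pyranone and side chain (oxirane formed last).
2. Cyclohexadiene ⇐ disrotatory 6π-electrocyclisation of an (E,Z,E,E)-tetraenyl pyranone, with the helical sense chosen by a bifunctional squaramide organocatalyst (carbocycle formed second; proposed new step).
3. Tetraene ⇐ Suzuki–Miyaura union of a (Z)-dienyl iodide carrying the pyranone with a dienyl boronate carrying the side chain.
4. Dienyl boronate ⇐ Wittig and boron–Wittig homologation of the L-proline aldol dimer of propanal, which sets the side-chain methyl centre first; the carbinol is oxidised to the ketone late.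
5. Dienyl iodide ⇐ 2-ethyl-6-methoxy-3,5-dimethyl-4-pyranone (pyranone ring formed first, from 4-methylheptane-3,5-dione and CO2) plus (Z)-3-iodo-2-methylacrolein by aldol–elimination.

Assumption: the (E,Z,E,E)-tetraene made in step 10 is taken to survive for hours at or below 0 °C in the dark, its uncatalysed ring closure needing gentle heating.

**Route**

Step 1
Reactants: 1 propanal (2 equiv); 2 ethyl 2-(triphenylphosphoranylidene)propanoate
Product: 4 ethyl (2E,4R,5S)-5-hydroxy-2,4-dimethylhept-2-enoate, via anti-aldol aldehyde 3 (not isolated)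
Conditions: L-proline (10 mol%), DMF, 4 °C, slow addition of 1; then 2, rt
Reagents that add atoms: none
Why: L-proline enamine catalysis (direct asymmetric aldol of propanal through the hydrogen-bonded chair transition state) sets the first stereocentres, the 2S methyl centre of 3 being the side-chain methyl centre of the target (about 99% ee, anti:syn about 4:1); in situ Wittig olefination with the stabilised ylide gives the E enoate, and the minor carbinol epimer is removed by chromatography (it would converge at step 12 anyway).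

Step 2
Reactants: 4 ethyl (2E,4R,5S)-5-hydroxy-2,4-dimethylhept-2-enoate
Product: 5 (2E,4R,5S)-2,4-dimethylhept-2-ene-1,5-diol
Conditions: iBu2AlH (3.3 equiv), CH2Cl2, −78 → 0 °C; aq. potassium sodium tartrate work-up
Reagents that add atoms: none
Why: 1,2-reduction of the enoate by the aluminium hydride gives the allylic alcohol without touching the stereocentres or the alkene geometry.

Step 3
Reactants: 5 (2E,4R,5S)-2,4-dimethylhept-2-ene-1,5-diol
Product: 6 (2E,4R,5S)-5-hydroxy-2,4-dimethylhept-2-enal
Conditions: MnO2 (15 equiv), CH2Cl2, rt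
Reagents that add atoms: none
Why: MnO2 oxidises only the allylic primary alcohol, leaving the non-allylic secondary carbinol (chemoselective allylic oxidation).

Step 4
Reactants: 6 (2E,4R,5S)-5-hydroxy-2,4-dimethylhept-2-enal; 7 1,1-bis(4,4,5,5-tetramethyl-1,3,2-dioxaborolan-2-yl)ethane
Product: 8 (3S,4R,5E,7Z)-4,6-dimethyl-8-(4,4,5,5-tetramethyl-1,3,2-dioxaborolan-2-yl)nona-5,7-dien-3-ol
Conditions: 7 (2.5 equiv), lithium 2,2,6,6-tetramethylpiperidide (2.4 equiv), THF, 0 °C; then 6, −78 °C → rt
Reagents that add atoms: none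
Why: boron–Wittig olefination, in which the lithiated geminal diboronate adds to the aldehyde and syn B–O elimination leaves the aldehyde-derived chain trans to the remaining boron, giving the trisubstituted alkenyl boronate with the geometry needed for coupling (one extra equivalent of the carbanion is consumed by the free hydroxyl).

Step 5
Reactants: 9 4-methylheptane-3,5-dione
Product: 11 6-ethyl-4-hydroxy-3,5-dimethyl-2H-pyran-2-one, via diketo acid 10 (not isolated)
Conditions: LiN(iPr)2 (2.2 equiv), THF, −78 → 0 °C; CO2 (gas), −78 °C; aq. HCl; then 1,1′-carbonyldiimidazole, THF, rt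
Reagents that add atoms: carbon dioxide O=C=O
Why: carboxylation of the β-diketone dianion at its terminal carbanion (the diketone is symmetrical, so only one dianion exists) followed by lactonisation of the activated acid onto the δ-enol oxygen gives the 4-hydroxy-2-pyranone (dianion carboxylation and cyclodehydration).

Step 6
Reactants: 11 6-ethyl-4-hydroxy-3,5-dimethyl-2H-pyran-2-one
Product: 12 2-ethyl-6-methoxy-3,5-dimethyl-4H-pyran-4-one
Conditions: MeOTf (1.3 equiv), CH2Cl2, rt; aq. NaHCO3 work-up
Reagents that add atoms: methyl trifluoromethanesulfonate COS(=O)(=O)C(F)(F)F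
Why: the hard methylating agent alkylates the lactone carbonyl oxygen of the neutral hydroxypyranone, and proton loss gives the 2-methoxy-4-pyranone (regioselective O-methylation).

Step 7
Reactants: 13 prop-2-yn-1-ol
Product: 15 (Z)-3-iodo-2-methylprop-2-en-1-ol, via alkenylmagnesium alkoxide 14 (not isolated)
Conditions: MeMgBr (2.5 equiv), CuI (10 mol%), THF, −10 °C → rt; then I2, −10 °C
Reagents that add atoms: methylmagnesium bromide C[Mg]Br; iodine II
Why: alkoxide-directed, copper-catalysed anti-carbomagnesiation puts the methyl group on the internal carbon and magnesium cis to the CH2O group, and iodinolysis with retention gives the Z vinyl iodide.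

Step 8
Reactants: 15 (Z)-3-iodo-2-methylprop-2-en-1-ol
Product: 16 (Z)-3-iodo-2-methylprop-2-enal
Conditions: MnO2 (15 equiv), CH2Cl2, rt, dark
Reagents that add atoms: none
Why: neutral allylic oxidation with MnO2 keeps the Z geometry of the sensitive β-iodo enal, which is used crude.

Step 9
Reactants: 12 2-ethyl-6-methoxy-3,5-dimethyl-4H-pyran-4-one; 16 (Z)-3-iodo-2-methylprop-2-enal
Product: 19 2-[(2E,4Z)-5-iodo-4-methylpenta-2,4-dien-2-yl]-6-methoxy-3,5-dimethyl-4H-pyran-4-one, via lithium aldolate 17 (not isolated), via aldol mesylate 18 (not isolated)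
Conditions: LiN(SiMe3)2 (1.1 equiv), THF, −78 °C; then 16; then MsCl, −78 → 0 °C; then DBU, rt
Reagents that add atoms: none
Why: vinylogous aldol addition of the lithiated 2-ethyl group to the aldehyde, O-mesylation and base-induced elimination give the E trisubstituted alkene conjugated to the pyranone; the two transient, uncontrolled centres of 17 and 18 are erased in the same flask.

Step 10
Reactants: 8 (3S,4R,5E,7Z)-4,6-dimethyl-8-(4,4,5,5-tetramethyl-1,3,2-dioxaborolan-2-yl)nona-5,7-dien-3-ol; 19 2-[(2E,4Z)-5-iodo-4-methylpenta-2,4-dien-2-yl]-6-methoxy-3,5-dimethyl-4H-pyran-4-one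
Product: 20 2-[(2E,4Z,6E,8E,10R,11S)-11-hydroxy-4,6,8,10-tetramethyltrideca-2,4,6,8-tetraen-2-yl]-6-methoxy-3,5-dimethyl-4H-pyran-4-one
Conditions: Pd(PPh3)4 (10 mol%), TlOEt (1.5 equiv), degassed THF/H2O 3:1, 0 °C, dark; cold work-up, used at once
Reagents that add atoms: none
Why: Suzuki–Miyaura coupling proceeds with retention at both sp2 carbons, and the thallium base makes transmetalation fast enough at 0 °C to deliver the (E,Z,E,E)-tetraene below the temperature of its thermal ring closure.

Step 11
Reactants: 20 2-[(2E,4Z,6E,8E,10R,11S)-11-hydroxy-4,6,8,10-tetramethyltrideca-2,4,6,8-tetraen-2-yl]-6-methoxy-3,5-dimethyl-4H-pyran-4-one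
Product: 21 2-[(1R,6S)-6-[(2E,4R,5S)-5-hydroxy-4-methylhept-2-en-2-yl]-1,3,5-trimethylcyclohexa-2,4-dien-1-yl]-6-methoxy-3,5-dimethyl-4H-pyran-4-one
Conditions: quinine- or quinidine-derived squaramide, 3-[3,5-bis(trifluoromethyl)anilino]-4-[(9-deoxy-epi-quinin-9-yl or 9-deoxy-epi-quinidin-9-yl)amino]cyclobut-3-ene-1,2-dione (20 mol%, the pseudo-enantiomer that delivers the 1R,6S ring, fixed by a two-run screen), toluene (0.02 M), 4 Å molecular sieves, 0 °C, dark
Reagents that add atoms: none
Why: Proposed new method: a hydrogen-bond-templated, catalyst-controlled torquoselective 6π-electrocyclisation, in which the squaramide N–H pair binds the pyranone C=O while the quinuclidine nitrogen accepts the side-chain O–H; both contacts can be held at once only in the folded s-cis,s-cis helical conformer where the two outside terminal groups converge, which is the near-attack geometry of the thermally allowed disrotatory closure, so binding pre-pays the conformational cost (rate gain at 0 °C, where unbound 20 closes only slowly) and, because the catalyst and the existing side-chain centres make the two helical complexes diastereomeric, only one helix closes, setting C1 (R) and C6 (S) of the new ring, while the cis relation of pyranone and side chain is fixed by orbital symmetry from the E,Z,E triene; the closest known reaction types are the uncatalysed thermal 6π closure of E,Z,E-trienyl pyranones, carbonyl-binding (Lewis acid) acceleration of 6π-electrocyclisations and two-point squaramide–amine recognition in bifunctional organocatalysis.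

Step 12
Reactants: 21 2-[(1R,6S)-6-[(2E,4R,5S)-5-hydroxy-4-methylhept-2-en-2-yl]-1,3,5-trimethylcyclohexa-2,4-dien-1-yl]-6-methoxy-3,5-dimethyl-4H-pyran-4-one
Product: 22 2-methoxy-3,5-dimethyl-6-[(1R,6S)-1,3,5-trimethyl-6-[(2E,4R)-4-methyl-5-oxohept-2-en-2-yl]cyclohexa-2,4-dien-1-yl]-4H-pyran-4-one
Conditions: Dess–Martin periodinane (1.3 equiv), pyridine, CH2Cl2, 0 °C → rt
Reagents that add atoms: none
Why: Dess–Martin oxidation of the secondary carbinol is non-basic, so the now α-keto, allylic methyl centre is not epimerised and the β,γ-alkene does not move into conjugation.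

Step 13
Reactants: 22 2-methoxy-3,5-dimethyl-6-[(1R,6S)-1,3,5-trimethyl-6-[(2E,4R)-4-methyl-5-oxohept-2-en-2-yl]cyclohexa-2,4-dien-1-yl]-4H-pyran-4-one
Product: 23 2-methoxy-3,5-dimethyl-6-[(1R,4R,5R,6S)-2,4,6-trimethyl-5-[(2E,4R)-4-methyl-5-oxohept-2-en-2-yl]-7-oxabicyclo[4.1.0]hept-2-en-4-yl]-4H-pyran-4-one
Conditions: dimethyldioxirane (1.05 equiv, acetone solution), CH2Cl2, −40 → −20 °C
Reagents that add atoms: dimethyldioxirane CC1(C)OO1
Why: electrophilic dioxirane epoxidation (concerted oxygen transfer) should take the diene double bond next to the tertiary ring carbon (C4=C5 of 22) rather than the one next to the quaternary carbon or the doubly flanked side-chain alkene, from the ring face opposite the cis pyranone and side chain, which sets both oxirane centres as in the target under neutral conditions.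

**Compound list**
1 | propanal | CCC=O | starting material
2 | ethyl 2-(triphenylphosphoranylidene)propanoate | CCOC(=O)C(C)=P(c1ccccc1)(c1ccccc1)c1ccccc1 | starting material
3 | (2S,3S)-3-hydroxy-2-methylpentanal | CC[C@H](O)[C@H](C)C=O | intermediate
4 | ethyl (2E,4R,5S)-5-hydroxy-2,4-dimethylhept-2-enoate | CC[C@H](O)[C@H](C)/C=C(\C)C(=O)OCC | intermediate
5 | (2E,4R,5S)-2,4-dimethylhept-2-ene-1,5-diol | CC[C@H](O)[C@H](C)/C=C(\C)CO | intermediate
6 | (2E,4R,5S)-5-hydroxy-2,4-dimethylhept-2-enal | CC[C@H](O)[C@H](C)/C=C(\C)C=O | intermediate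
7 | 1,1-bis(4,4,5,5-tetramethyl-1,3,2-dioxaborolan-2-yl)ethane | CC(B1OC(C)(C)C(C)(C)O1)B1OC(C)(C)C(C)(C)O1 | starting material
8 | (3S,4R,5E,7Z)-4,6-dimethyl-8-(4,4,5,5-tetramethyl-1,3,2-dioxaborolan-2-yl)nona-5,7-dien-3-ol | CC[C@H](O)[C@H](C)/C=C(\C)/C=C(\C)B1OC(C)(C)C(C)(C)O1 | intermediate
9 | 4-methylheptane-3,5-dione | CCC(=O)C(C)C(=O)CC | starting material
10 | 2,4-dimethyl-3,5-dioxoheptanoic acid (enolisable; no fixed configuration) | CCC(=O)C(C)C(=O)C(C)C(=O)O | intermediate
11 | 6-ethyl-4-hydroxy-3,5-dimethyl-2H-pyran-2-one | CCc1oc(=O)c(C)c(O)c1C | intermediate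
12 | 2-ethyl-6-methoxy-3,5-dimethyl-4H-pyran-4-one | CCc1oc(OC)c(C)c(=O)c1C | intermediate
13 | prop-2-yn-1-ol | C#CCO | starting material
14 | bromomagnesium (Z)-3-(bromomagnesio)-2-methylprop-2-en-1-olate | Br[Mg]/C=C(/C)CO[Mg]Br | intermediate
15 | (Z)-3-iodo-2-methylprop-2-en-1-ol | I/C=C(/C)CO | intermediate
16 | (Z)-3-iodo-2-methylprop-2-enal | I/C=C(/C)C=O | intermediate
17 | lithium (4Z)-5-iodo-2-(6-methoxy-3,5-dimethyl-4-oxo-4H-pyran-2-yl)-4-methylpent-4-en-3-olate (racemic diastereomer mixture) | [Li+].[O-]C(C(C)c1oc(OC)c(C)c(=O)c1C)/C(C)=C\I | intermediate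
18 | (4Z)-5-iodo-2-(6-methoxy-3,5-dimethyl-4-oxo-4H-pyran-2-yl)-4-methylpent-4-en-3-yl methanesulfonate (racemic diastereomer mixture) | CS(=O)(=O)OC(C(C)c1oc(OC)c(C)c(=O)c1C)/C(C)=C\I | intermediate
19 | 2-[(2E,4Z)-5-iodo-4-methylpenta-2,4-dien-2-yl]-6-methoxy-3,5-dimethyl-4H-pyran-4-one | I/C=C(/C)\C=C(/C)c1oc(OC)c(C)c(=O)c1C | intermediate
20 | 2-[(2E,4Z,6E,8E,10R,11S)-11-hydroxy-4,6,8,10-tetramethyltrideca-2,4,6,8-tetraen-2-yl]-6-methoxy-3,5-dimethyl-4H-pyran-4-one | CC[C@H](O)[C@H](C)/C=C(\C)/C=C(\C)/C=C(/C)\C=C(/C)c1oc(OC)c(C)c(=O)c1C | intermediate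
21 | 2-[(1R,6S)-6-[(2E,4R,5S)-5-hydroxy-4-methylhept-2-en-2-yl]-1,3,5-trimethylcyclohexa-2,4-dien-1-yl]-6-methoxy-3,5-dimethyl-4H-pyran-4-one (pyranone and side chain cis) | CC[C@H](O)[C@H](C)/C=C(\C)[C@H]1C(C)=CC(C)=C[C@@]1(C)c1oc(OC)c(C)c(=O)c1C | intermediate
22 | 2-methoxy-3,5-dimethyl-6-[(1R,6S)-1,3,5-trimethyl-6-[(2E,4R)-4-methyl-5-oxohept-2-en-2-yl]cyclohexa-2,4-dien-1-yl]-4H-pyran-4-one | CCC(=O)[C@H](C)/C=C(\C)[C@H]1C(C)=CC(C)=C[C@@]1(C)c1oc(OC)c(C)c(=O)c1C | intermediate
23 | 2-methoxy-3,5-dimethyl-6-[(1R,4R,5R,6S)-2,4,6-trimethyl-5-[(2E,4R)-4-methyl-5-oxohept-2-en-2-yl]-7-oxabicyclo[4.1.0]hept-2-en-4-yl]-4H-pyran-4-one (oxirane trans to pyranone and side chain) | CCC(=O)[C@H](C)/C=C(\C)[C@H]1[C@]2(C)O[C@@H]2C(C)=C[C@@]1(C)c1oc(OC)c(C)c(=O)c1C | target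

**Step count and risks**

Total: 13 steps. Longest linear sequence: 8 steps (1, 2, 3, 4, 10, 11, 12, 13, from propanal). The two branches to iodide 19 are 3 steps each before the coupling.

The three steps most likely to fail:

Step 11 (the proposed new step). The catalyst may give too little rate gain over the uncatalysed closure, or no helical preference; the sense of induction is not assigned in advance. The fallback uses known chemistry and sets out from 20. Tetraene 20 is warmed without catalyst in toluene at 60 °C in the dark, and the thermal disrotatory 6π-electrocyclisation gives 21 together with its ring diastereomer 2-[(1S,6R)-6-[(2E,4R,5S)-5-hydroxy-4-methylhept-2-en-2-yl]-1,3,5-trimethylcyclohexa-2,4-dien-1-yl]-6-methoxy-3,5-dimethyl-4H-pyran-4-one F1, in roughly equal amounts because the remote side-chain centres do not bias the closure. Both are single enantiomers thanks to step 1, so they are separated as diastereomers by preparative HPLC on silica, F1 is set aside, and the route is rejoined at 21.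

Step 13. The dioxirane may also attack the side-chain alkene or the other diene double bond, or give a mixture of faces. The fallback sets out from 22 and returns directly at 23. It replaces substrate-controlled dioxirane transfer by catalyst-controlled oxo-manganese transfer (Jacobsen–Katsuki epoxidation): the matched enantiomer of (salen)MnCl (trivalent manganese; salen = N,N′-bis(3,5-di-tert-butylsalicylidene)-1,2-cyclohexanediamine), mCPBA and N-methylmorpholine N-oxide in CH2Cl2 at −78 °C. This catalyst class reacts with conjugated alkenes far faster than with isolated ones and its bulk favours the diene terminus away from the quaternary carbon. No new compound is made (F0).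

Step 4. The boron–Wittig step may give poor geometry at the new trisubstituted alkene, or suffer from the free hydroxyl. The fallback sets out from 6 and builds the same boronate by alkyne hydroboration. Enal 6 is homologated with dimethyl (1-diazo-2-oxopropyl)phosphonate and K2CO3 in methanol to the terminal enyne (3S,4R,5E)-4,6-dimethyloct-5-en-7-yn-3-ol F2. Its dianion (n-BuLi, 2.1 equiv, THF, −78 °C) is C-methylated with MeI to (3S,4R,5E)-4,6-dimethylnon-5-en-7-yn-3-ol F3. Syn hydroboration with pinacolborane and catalytic Cp2Zr(H)Cl then places boron on the methyl-bearing alkyne carbon, and the route is rejoined at 8.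

Further compounds
F1 | step 11 | 2-[(1S,6R)-6-[(2E,4R,5S)-5-hydroxy-4-methylhept-2-en-2-yl]-1,3,5-trimethylcyclohexa-2,4-dien-1-yl]-6-methoxy-3,5-dimethyl-4H-pyran-4-one | CC[C@H](O)[C@H](C)/C=C(\C)[C@@H]1C(C)=CC(C)=C[C@]1(C)c1oc(OC)c(C)c(=O)c1C
F2 | step 4 | (3S,4R,5E)-4,6-dimethyloct-5-en-7-yn-3-ol | CC[C@H](O)[C@H](C)/C=C(\C)C#C
F3 | step 4 | (3S,4R,5E)-4,6-dimethylnon-5-en-7-yn-3-ol | CC[C@H](O)[C@H](C)/C=C(\C)C#CC
F0 | step 13 | none | none
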